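**Retrosynthetic overview**
1. Target 19 ⇐ 17 + 18 (senecioate installed last); 17 ⇐ 15 by hydroxylation of the C6 enolate (C6–O bond, trans to the side chain).
2. 15 ⇐ 12 + 13 (angelate); 12 ⇐ enone 9 by the proposed C8-alkoxide-tethered zinc peroxide epoxidation (C2–C3 oxirane syn to the side chain).
3. 9 ⇐ 7 + 8 (cross-metathesis, prenyl terminus); 7 ⇐ enal 4 + 5 (asymmetric allylation: C8–C9 bond and C8 stereocentre).
4. 4 ⇐ 2 ⇐ (R)-carvone 1 (allylic chlorination, then N-oxide oxidation of the isopropenyl methyl).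
5. Ring order: the six-membered carbocycle and C5 come intact from 1; the oxirane is the only ring made, in step 5.

Assumption: the ester written OC(=O)/C(C)=C\C is read as the (2Z) angelate and all five stereocentres as S; carvone numbering is used for positions (ring C1 carbonyl, C2 methyl-bearing, C5 side-chain-bearing, C6 acyloxy-bearing; side chain C7(=CH2)–C8(O)–C9–C10=C11).

Step 1
Reactants: 1 (R)-(−)-carvone
Product: 2 (5R)-5-(3-chloroprop-1-en-2-yl)-2-methylcyclohex-2-en-1-one
Conditions: Ca(OCl)2, CO2 (solid), CH2Cl2/H2O, 0 °C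
Reagents that add atoms: calcium hypochlorite, [Ca+2].[O-]Cl.[O-]Cl
Why: Ene-type allylic chlorination: HOCl formed in situ adds Cl+ to the terminal carbon of the electron-rich 1,1-disubstituted alkene and a methyl proton is lost, which gives the 2-substituted allyl chloride while the electron-poor enone and the C5 stereocentre are untouched.

Step 2
Reactants: 2 (5R)-5-(3-chloroprop-1-en-2-yl)-2-methylcyclohex-2-en-1-one
Product: 4 2-[(1R)-4-methyl-5-oxocyclohex-3-en-1-yl]prop-2-enal, via alkoxyammonium chloride 3 (not isolated)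
Conditions: Me3NO (anhydrous, 4 equiv), DMSO, 40 °C
Reagents that add atoms: trimethylamine N-oxide, C[N+](C)(C)[O-]
Why: Ganem oxidation (N-oxide variant of the Kornblum oxidation): SN2 O-alkylation of Me3NO by the primary allylic chloride gives salt 3, which loses trimethylamine by E2-type deprotonation to unveil the 2-substituted acrolein under conditions too mild to epimerise C5.

Step 3
Reactants: 4 2-[(1R)-4-methyl-5-oxocyclohex-3-en-1-yl]prop-2-enal; 5 (−)-B-allyldiisopinocampheylborane
Product: 7 (5R)-5-[(3S)-3-hydroxyhexa-1,5-dien-2-yl]-2-methylcyclohex-2-en-1-one, via borinate ester 6 (not isolated)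
Conditions: Et2O, −78 °C, 3 h; then HOCH2CH2NH2, 25 °C
Reagents that add atoms: none
Why: Brown asymmetric allylboration: the allyl group is delivered through a chair Zimmerman–Traxler transition state to the Si face of the aldehyde under control of the (+)-α-pinene-derived ligands, which sets C8 as S (expected about 95:5, minor epimer removed by chromatography), the ketone being inert at −78 °C and the ethanolamine work-up avoiding alkaline peroxide that would epoxidise the enone.

Step 4
Reactants: 7 (5R)-5-[(3S)-3-hydroxyhexa-1,5-dien-2-yl]-2-methylcyclohex-2-en-1-one; 8 2-methylbut-2-ene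
Product: 9 (5R)-5-[(3S)-3-hydroxy-6-methylhepta-1,5-dien-2-yl]-2-methylcyclohex-2-en-1-one
Conditions: second-generation Grubbs catalyst RuCl2(=CHPh)(PCy3)(H2IMes) (5 mol%), 8 (20 equiv), CH2Cl2, 40 °C
Reagents that add atoms: none
Why: Olefin cross-metathesis: only the monosubstituted vinyl group initiates on ruthenium and exchanges its terminus for the isopropylidene of excess 8 (propene is lost), while the 1,1-disubstituted alkene flanked by two branched carbons and the enone stay inert; no stereocentre is touched.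

Step 5
Reactants: 9 (5R)-5-[(3S)-3-hydroxy-6-methylhepta-1,5-dien-2-yl]-2-methylcyclohex-2-en-1-one
Product: 12 (1S,4R,6S)-4-[(3S)-3-hydroxy-6-methylhepta-1,5-dien-2-yl]-1-methyl-7-oxabicyclo[4.1.0]heptan-2-one, via ethylzinc alkoxide 10 (not isolated), via zinc tert-butylperoxide 11 (not isolated)
Conditions: Et2Zn (1.05 equiv), PhMe (degassed), −20 °C; then t-BuOOH (anhydrous in decane, 1.1 equiv), −20 to 0 °C; then H2O
Reagents that add atoms: tert-butyl hydroperoxide, CC(C)(C)OO
Why: Proposed new method: deprotonation of the C8 hydroxyl by Et2Zn and protonolysis of the remaining Zn–Et bond by t-BuOOH place a tert-butylperoxide ligand on the substrate-bound zinc (11), whose zinc-bound peroxide oxygen can reach C3 only on the side-chain face through the half-chair in which the C5 substituent is axial (an easily populated conformer, since C1 and C3 are sp2 and carry no syn-axial hydrogens), so that stereoelectronically favoured axial conjugate attack through an eight-membered zinc chelate, followed by closure of the zinc enolate onto oxygen with loss of tert-butoxide, gives the C2–C3 oxirane syn to the side chain (2S,3S), the opposite of the trans selectivity of intermolecular alkaline peroxide, while zinc peroxides leave the isolated alkenes alone; closest known reaction types: Weitz–Scheffer epoxidation of enones by alkoxide-ligated zinc alkylperoxides and hydroxyl-directed nucleophilic epoxidation of 4-hydroxy enones.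

Step 6
Reactants: 12 (1S,4R,6S)-4-[(3S)-3-hydroxy-6-methylhepta-1,5-dien-2-yl]-1-methyl-7-oxabicyclo[4.1.0]heptan-2-one; 13 angelic acid
Product: 15 (1S,4R,6S)-1-methyl-4-[(3S)-6-methyl-3-{[(2Z)-2-methylbut-2-enoyl]oxy}hepta-1,5-dien-2-yl]-7-oxabicyclo[4.1.0]heptan-2-one, via mixed anhydride 14 (not isolated)
Conditions: 13, 2,4,6-Cl3C6H2COCl, Et3N, PhMe, 25 °C, filter; then 12, PhMe, 80 °C
Reagents that add atoms: none
Why: Yamaguchi-type mixed-anhydride esterification: the alcohol attacks the unhindered angeloyl carbonyl of 14 (the aroyl carbonyl is shielded by two ortho chlorines) without any nucleophilic catalyst, the condition known to suppress Z to E isomerisation to the tiglate; no stereocentre is touched.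

Step 7
Reactants: 15 (1S,4R,6S)-1-methyl-4-[(3S)-6-methyl-3-{[(2Z)-2-methylbut-2-enoyl]oxy}hepta-1,5-dien-2-yl]-7-oxabicyclo[4.1.0]heptan-2-one
Product: 17 (1S,3S,4S,6S)-3-hydroxy-1-methyl-4-[(3S)-6-methyl-3-{[(2Z)-2-methylbut-2-enoyl]oxy}hepta-1,5-dien-2-yl]-7-oxabicyclo[4.1.0]heptan-2-one, via potassium enolate 16 (not isolated)
Conditions: KN(SiMe3)2 (1.1 equiv), THF, −78 °C; then 2-(phenylsulfonyl)-3-phenyloxaziridine (1.3 equiv), −78 °C; then AcOH
Reagents that add atoms: 2-(phenylsulfonyl)-3-phenyloxaziridine, O=S(=O)(N1OC1c1ccccc1)c1ccccc1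
Why: Davis enolate oxidation: deprotonation can occur only at C6 (C2 is quaternary), and the N-sulfonyloxaziridine transfers oxygen to the enolate face anti to both the adjacent C5 side chain and the oxirane, which sets C6 as S (5,6-trans), the ketone being far more acidic than the angelate γ-hydrogens.

Step 8
Reactants: 17 (1S,3S,4S,6S)-3-hydroxy-1-methyl-4-[(3S)-6-methyl-3-{[(2Z)-2-methylbut-2-enoyl]oxy}hepta-1,5-dien-2-yl]-7-oxabicyclo[4.1.0]heptan-2-one; 18 3-methylbut-2-enoyl chloride
Product: 19 (1S,3S,4S,6S)-1-methyl-4-[(3S)-6-methyl-3-{[(2Z)-2-methylbut-2-enoyl]oxy}hepta-1,5-dien-2-yl]-2-oxo-7-oxabicyclo[4.1.0]heptan-3-yl 3-methylbut-2-enoate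
Conditions: pyridine, DMAP (10 mol%), CH2Cl2, 0 to 25 °C
Reagents that add atoms: none
Why: DMAP-catalysed acylation (nucleophilic acyl substitution) of the secondary α-hydroxy ketone by the acid chloride; pyridine is too weak a base to deconjugate the senecioyl unit through a vinylketene or to epimerise C6, which already holds the more stable trans position.

**Compound list**
1 | (R)-(−)-carvone, (5R)-2-methyl-5-(prop-1-en-2-yl)cyclohex-2-en-1-one | C=C(C)[C@@H]1CC=C(C)C(=O)C1 | starting material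
2 | (5R)-5-(3-chloroprop-1-en-2-yl)-2-methylcyclohex-2-en-1-one | C=C(CCl)[C@@H]1CC=C(C)C(=O)C1 | intermediate
3 | trimethyl({2-[(1R)-4-methyl-5-oxocyclohex-3-en-1-yl]prop-2-en-1-yl}oxy)azanium chloride (alkoxyammonium chloride) | C=C(CO[N+](C)(C)C)[C@@H]1CC=C(C)C(=O)C1.[Cl-] | intermediate
4 | 2-[(1R)-4-methyl-5-oxocyclohex-3-en-1-yl]prop-2-enal | C=C(C=O)[C@@H]1CC=C(C)C(=O)C1 | intermediate
5 | (−)-B-allyldiisopinocampheylborane, allylbis[(1R,2S,3R,5R)-2,6,6-trimethylbicyclo[3.1.1]heptan-3-yl]borane (from (+)-α-pinene; commercial pentane solution) | C=CCB([C@@H]1C[C@@H]2C[C@H]([C@H]1C)C2(C)C)[C@@H]1C[C@@H]2C[C@H]([C@H]1C)C2(C)C | starting material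
6 | (3S)-2-[(1R)-4-methyl-5-oxocyclohex-3-en-1-yl]hexa-1,5-dien-3-yl bis[(1R,2S,3R,5R)-2,6,6-trimethylbicyclo[3.1.1]heptan-3-yl]borinate (borinate ester) | C=C([C@H](CC=C)OB([C@@H]1C[C@@H]2C[C@H]([C@H]1C)C2(C)C)[C@@H]1C[C@@H]2C[C@H]([C@H]1C)C2(C)C)[C@@H]1CC=C(C)C(=O)C1 | intermediate
7 | (5R)-5-[(3S)-3-hydroxyhexa-1,5-dien-2-yl]-2-methylcyclohex-2-en-1-one | C=C([C@H](CC=C)O)[C@@H]1CC=C(C)C(=O)C1 | intermediate
8 | 2-methylbut-2-ene | CC=C(C)C | starting material
9 | (5R)-5-[(3S)-3-hydroxy-6-methylhepta-1,5-dien-2-yl]-2-methylcyclohex-2-en-1-one | C=C([C@H](CC=C(C)C)O)[C@@H]1CC=C(C)C(=O)C1 | intermediate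
10 | ethyl{[(3S)-6-methyl-2-[(1R)-4-methyl-5-oxocyclohex-3-en-1-yl]hepta-1,5-dien-3-yl]oxy}zinc (ethylzinc alkoxide of 9) | C=C([C@H](CC=C(C)C)O[Zn]CC)[C@@H]1CC=C(C)C(=O)C1 | intermediate
11 | (tert-butylperoxy){[(3S)-6-methyl-2-[(1R)-4-methyl-5-oxocyclohex-3-en-1-yl]hepta-1,5-dien-3-yl]oxy}zinc (zinc tert-butylperoxide of 9) | C=C([C@H](CC=C(C)C)O[Zn]OOC(C)(C)C)[C@@H]1CC=C(C)C(=O)C1 | intermediate
12 | (1S,4R,6S)-4-[(3S)-3-hydroxy-6-methylhepta-1,5-dien-2-yl]-1-methyl-7-oxabicyclo[4.1.0]heptan-2-one (oxirane cis to the side chain) | C=C([C@H](CC=C(C)C)O)[C@@H]1C[C@@H]2O[C@]2(C)C(=O)C1 | intermediate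
13 | angelic acid, (2Z)-2-methylbut-2-enoic acid | C/C=C(/C)C(=O)O | starting material
14 | (2Z)-2-methylbut-2-enoic 2,4,6-trichlorobenzoic anhydride (mixed anhydride) | C/C=C(/C)C(=O)OC(=O)c1c(Cl)cc(Cl)cc1Cl | intermediate
15 | (1S,4R,6S)-1-methyl-4-[(3S)-6-methyl-3-{[(2Z)-2-methylbut-2-enoyl]oxy}hepta-1,5-dien-2-yl]-7-oxabicyclo[4.1.0]heptan-2-one | C=C([C@H](CC=C(C)C)OC(=O)/C(C)=C\C)[C@@H]1C[C@@H]2O[C@]2(C)C(=O)C1 | intermediate
16 | potassium enolate of 15 (C1–O−, C1=C6) | C=C([C@H](CC=C(C)C)OC(=O)/C(C)=C\C)[C@@H]1C[C@@H]2O[C@]2(C)C([O-])=C1.[K+] | intermediate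
17 | (1S,3S,4S,6S)-3-hydroxy-1-methyl-4-[(3S)-6-methyl-3-{[(2Z)-2-methylbut-2-enoyl]oxy}hepta-1,5-dien-2-yl]-7-oxabicyclo[4.1.0]heptan-2-one | C=C([C@H](CC=C(C)C)OC(=O)/C(C)=C\C)[C@@H]1C[C@@H]2O[C@]2(C)C(=O)[C@H]1O | intermediate
18 | 3-methylbut-2-enoyl chloride (senecioyl chloride) | CC(C)=CC(=O)Cl | starting material
19 | (1S,3S,4S,6S)-1-methyl-4-[(3S)-6-methyl-3-{[(2Z)-2-methylbut-2-enoyl]oxy}hepta-1,5-dien-2-yl]-2-oxo-7-oxabicyclo[4.1.0]heptan-3-yl 3-methylbut-2-enoate (CNP0333561.1) | C=C([C@H](CC=C(C)C)OC(=O)/C(C)=C\C)[C@@H]1C[C@@H]2O[C@]2(C)C(=O)[C@H]1OC(=O)C=C(C)C | target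

**Step count and risks**
Total step count: 8. Longest linear sequence: 8 steps (1 to 19; fully linear, the other starting materials 5, 8, 13 and 18 are bought).

The three steps most likely to fail:

Step 5 (the proposed new epoxidation). Aggregated zinc peroxide may also deliver oxygen between molecules, which would give the trans oxirane, and the zinc alkoxide may add reversibly to C3 (oxa-Michael). The fallback uses known chemistry, sets out from 9 and comes back to the route at 15, so it also replaces step 6. Alcohol 9 is esterified with 13 through mixed anhydride 14 under the conditions of step 6 to give the enone angelate F1. Luche reduction (NaBH4, CeCl3·7H2O, MeOH, −78 °C; axial hydride attack) gives the allylic alcohol F2 with the hydroxyl cis to the side chain. VO(acac)2/t-BuOOH (CH2Cl2, 0 °C) epoxidises only the allylic-alcohol alkene, syn to the hydroxyl, to give the epoxy alcohol F3. Dess–Martin periodinane (NaHCO3, CH2Cl2) oxidises F3 to 15, and the route goes on with step 7.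

Step 6 (angeloylation). The hindered allylic alcohol may react slowly, and prolonged heating risks partial Z to E isomerisation to the tiglate. The fallback sets out from 12 and comes back at 15, and builds the Z alkene on the ester instead of transferring it. Steglich esterification of 12 with 2-[bis(2,2,2-trifluoroethoxy)phosphoryl]propanoic acid (DCC, DMAP, CH2Cl2) gives the phosphonopropanoate F4. Still–Gennari olefination of F4 (KN(SiMe3)2, 18-crown-6, THF, −78 °C, then acetaldehyde) gives the (Z)-2-methylbut-2-enoate 15; the phosphonate α-hydrogen is far more acidic than the ketone α-hydrogens, so the epoxy ketone is not enolised.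

Step 7 (enolate hydroxylation). The potassium enolate could attack the angelate carbonyl (acyl transfer to C6), or facial selectivity could erode. The fallback sets out from 15 and comes back at 17 by a Rubottom oxidation. LiN(SiMe3)2 with Me3SiCl as internal quench (THF, −78 °C) gives the trimethylsilyl enol ether F5. Dimethyldioxirane (1.0 equiv, acetone/CH2Cl2, −78 °C) should epoxidise the electron-rich enol ether faster than the prenyl alkene, on the face anti to the side chain, to give the silyloxy oxirane F6. Aqueous citric acid in THF opens F6 to 17.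

**Further compounds**
F1 | step 5 | (3S)-6-methyl-2-[(1R)-4-methyl-5-oxocyclohex-3-en-1-yl]hepta-1,5-dien-3-yl (2Z)-2-methylbut-2-enoate (enone angelate) | C=C([C@H](CC=C(C)C)OC(=O)/C(C)=C\C)[C@@H]1CC=C(C)C(=O)C1
F2 | step 5 | (3S)-2-[(1R,5R)-5-hydroxy-4-methylcyclohex-3-en-1-yl]-6-methylhepta-1,5-dien-3-yl (2Z)-2-methylbut-2-enoate (allylic alcohol, hydroxyl cis to the side chain) | C=C([C@H](CC=C(C)C)OC(=O)/C(C)=C\C)[C@@H]1CC=C(C)[C@H](O)C1
F3 | step 5 | (3S)-2-[(1S,3S,5R,6R)-5-hydroxy-6-methyl-7-oxabicyclo[4.1.0]heptan-3-yl]-6-methylhepta-1,5-dien-3-yl (2Z)-2-methylbut-2-enoate (epoxy alcohol, oxirane and hydroxyl cis to the side chain) | C=C([C@H](CC=C(C)C)OC(=O)/C(C)=C\C)[C@@H]1C[C@@H]2O[C@]2(C)[C@H](O)C1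
F4 | step 6 | (3S)-6-methyl-2-[(1S,3R,6S)-6-methyl-5-oxo-7-oxabicyclo[4.1.0]heptan-3-yl]hepta-1,5-dien-3-yl 2-[bis(2,2,2-trifluoroethoxy)phosphoryl]propanoate (both epimers at the phosphonate carbon) | C=C([C@H](CC=C(C)C)OC(=O)C(C)P(=O)(OCC(F)(F)F)OCC(F)(F)F)[C@@H]1C[C@@H]2O[C@]2(C)C(=O)C1
F5 | step 7 | (3S)-6-methyl-2-{(1S,3R,6S)-6-methyl-5-[(trimethylsilyl)oxy]-7-oxabicyclo[4.1.0]hept-4-en-3-yl}hepta-1,5-dien-3-yl (2Z)-2-methylbut-2-enoate (trimethylsilyl enol ether) | C=C([C@H](CC=C(C)C)OC(=O)/C(C)=C\C)[C@@H]1C[C@@H]2O[C@]2(C)C(O[Si](C)(C)C)=C1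
F6 | step 7 | silyloxy oxirane: the C1–C6 epoxide of F5 on the face anti to the side chain and to the C2–C3 oxirane, C1 keeping the trimethylsilyloxy group | C=C([C@H](CC=C(C)C)OC(=O)/C(C)=C\C)[C@@H]1C[C@@H]2O[C@]2(C)[C@@]3(O[Si](C)(C)C)O[C@@H]13
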